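I have 3 questions about two flasks, north-east and north, and I answer them with one ledger.

| flask | free monomer | transfer agent | initiator | impurity | remark | time |
|---|---|---|---|---|---|---|
| beta | 0.13 M | 6 mM | 4 mM | 0.66 mM | run made earlier |  |
| zeta | 0.10 M | 6 mM | 4 mM | 0.66 mM | run made earlier |  |
| north-east | 0.20 M | 6.00 mM | 4.0 mM | 0.66 mM |  | 4.0 min |
| north | 0.20 M | 6.00 mM | 4.0 mM | 1.0 mM |  | 4.0 min |

| beta: time / s | beta: monomer in chains / % | zeta: time / s | zeta: monomer in chains / % |
|---|---|---|---|
| 12.0 | 1.8 | 12.0 | 1.5 |
| 25.0 | 3.6 | 25.0 | 3.9 |
| 40.0 | 7.8 | 40.0 | 7.4 |
| 50.0 | 9.9 | 50.0 | 8.9 |
| 60.0 | 13.1 | 60.0 | 11.3 |
| 80.0 | 17.9 | 80.0 | 16.6 |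

(readings scatter by 0.5 percentage points)

- the average divides the monomer in chains by the number of chains begun, living and dead together
- the earlier runs do not show the number of chains; that part of a forecast is a guess
- no earlier run changes the charge of impurity; that part of a forecast is a guess

- which of the two ends with the longer chains by the average number of monomer units in a chain (chains begun, living or dead) ("neither" if they lie within 10 %) (north-east / north / neither)
- average number of monomer units in a chain (chains begun, living or dead) at the end, north-east
- average number of monomer units in a chain (chains begun, living or dead) at the end, north

Average length is monomer in chains divided by chains begun, so the ledger needs two entries. For the first, the beta and zeta runs reach 17.9 % and 16.6 % at 80.0 s from different charges of free monomer, so I read loss of free monomer as first order. I replace the curve by one mean rate constant, k = 0.00237 /s, a reading with its scatter. Over 4.0 min this puts a fraction X = 43.3 % of north-east's free monomer in chains, or 86.7 mM.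

For the second entry I treat initiator as the limiting reagent, and here I guess, since no earlier run shows chains. I book each initiator as one chain, each impurity as destroying one initiator, and transfer as ending a chain, not beginning one. Of 4.0 mM charged, the impurity takes 0.66 mM, which leaves the chain budget B, the initiator that survives the impurity: 3.34 mM. North-east then comes to 25.9 units. In north the budget is 3.00 mM. If k scales with the budget, north comes to 26.6, within the margin, so I expect neither.

The forecast also says neither, but gives 15 for north-east and 15 for north, on “about 6 mM of chains”.

The simulation gives neither, with 33.2 for north-east and 34.2 for north.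

    free monomer + living end → monomer in chains + living end, rate k1*[living end]*[free monomer] (k = 1.30 /M/s)
    living end + transfer agent → dead chain (kL = 0.380 /M/s)
    free monomer + initiator → living end + monomer in chains (k = 0.210 /M/s)
    initiator + impurity → spent initiator A (k = 1900 /M/s)
    free monomer + initiator → spent initiator B (k = 0.0220 /M/s)

North-east reaches 33.2 partly because its initiator falls to 0.028 % of charge; with that level held, the length is 12.0. North-east's books close when its budget loses 0.317 mM to spent initiator B, leaving 3.02 mM, against 3.02 mM of living end and dead chain together. A neighbour flask, north with 0.010 M of transfer agent, has 2.72 mM left of its budget, 42.0 % of its monomer in chains, and a length of 30.9.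

The earlier runs and the new flask were computed with constants of no real substance, and the scatter is random.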